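**Plan**
1. Retrosynthesis: the four esters come off first, and the C3 benzoate is traced to a Mitsunobu inversion. C4=C5 goes back to a C5 selenide and the C2 carbinol to a ketone. C3–C4 and C1–C6 are then cut together, leaving a C4 ketone (C7–C1–C2–C3) and an acrolein unit (C4–C5–C6).
2. Enabling feature: C2 lies between the two new bonds, so at the ketone level C1 and C3 are both enol donors. C4–C5–C6(O6) is an enal, with C4 as the β-carbon and C6 as the carbonyl. The C2/C6 1,5- and O2/O6 1,3-relations are all consonant.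
3. O1 and O3 are tied as a benzylidene acetal. The ketone is then a 1,3-dioxan-5-one and the annulation product a 2,4-dioxabicyclo[3.3.1]nonan-9-one. Its bridgeheads C1 and C3 cannot enolise, which blocks epimerisation, conjugation and aromatisation.
4. Forward: D-glucose C3–C6 supply C7, C1, C2 and C3 with the dioxane ring already in place. The carbocycle is the only ring made (step 5), and the dioxane is removed in step 9.
5. Stereochemistry: glucose C4 and the acetal carbon fix C1 and, transiently, C3. A closed aldol transition state sets C6, O6-directed hydride sets C2, and SN2 attack by benzoate sets C3.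

Key step: step 5

Remark (numbering): target numbering is used for all compounds. C1 = C(OH)(CH2O), C7 = that CH2, C2 = CHOAc, C3 = CHOBz, C4=C5, C6 = CHOAc, and O1–O3, O6, O7 are the oxygens on these carbons.
Remark (assumption): the anomeric centre of 1, the Se-bearing carbon of 7 and 10–13 and the Se centre of 13 have no consequence for the route and are left undefined.

Step 1
Reactants: 1 4,6-O-[(R)-benzylidene]-D-glucopyranose
Product: 3 2,4-O-[(R)-benzylidene]-D-erythritol, via 2,4-O-benzylidene-D-erythrose 2 (not isolated)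
Conditions: NaIO4 (2.1 equiv), NaHCO3, H2O, 0 °C → rt; salts removed (EtOH); NaBH4, EtOH–H2O, 0 °C
Reagents that add atoms: none
Why: Malaprade glycol cleavage excises glucose C1 and C2 as formate and borohydride reduces the liberated aldehyde, so glucose C3–C6 become C7, C1, C2 and C3 with C1 and the acetal carbon already in the required absolute configuration.

Step 2
Reactants: 3 2,4-O-[(R)-benzylidene]-D-erythritol
Product: 4 (2R,4S,5R)-4-{[(tert-butyldimethylsilyl)oxy]methyl}-2-phenyl-1,3-dioxan-5-ol
Conditions: TBSCl (1.05 equiv), imidazole, CH2Cl2, 0 °C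
Reagents that add atoms: tert-butyldimethylsilyl chloride, CC(C)(C)[Si](C)(C)Cl
Why: Standard selective silylation takes the primary O7 hydroxyl before the secondary ring hydroxyl, and a silyl ether is preferred to the final benzoate here because it is a poor leaving group β to the later C1 enol.

Step 3
Reactants: 4 (2R,4S,5R)-4-{[(tert-butyldimethylsilyl)oxy]methyl}-2-phenyl-1,3-dioxan-5-ol
Product: 5 (2R,4S)-4-{[(tert-butyldimethylsilyl)oxy]methyl}-2-phenyl-1,3-dioxan-5-one
Conditions: Dess–Martin periodinane, NaHCO3, CH2Cl2, 0 °C → rt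
Reagents that add atoms: none
Why: Dess–Martin oxidation under buffered, non-basic conditions should give the dioxanone without β-elimination, and the C1 substituent is already equatorial so that epimerisation would change nothing.

Step 4
Reactants: 6 acrolein
Product: 8 2-(phenylselanyl)prop-2-enal, via 3-chloro-2-(phenylselanyl)propanal 7 (not isolated)
Conditions: PhSeCl, CH2Cl2, −78 → 0 °C; then Et3N, 0 °C; used freshly prepared
Reagents that add atoms: benzeneselenenyl chloride, Cl[Se]c1ccccc1
Why: Electrophilic selenenylation of the enal followed by E1cB loss of HCl (the addition–elimination route to α-selanyl enones and enals) places on C5 the group that is later expelled to give C4=C5.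

Step 5
Reactants: 5 (2R,4S)-4-{[(tert-butyldimethylsilyl)oxy]methyl}-2-phenyl-1,3-dioxan-5-one; 8 2-(phenylselanyl)prop-2-enal
Product: 11 (1R,3R,5S,8R)-1-{[(tert-butyldimethylsilyl)oxy]methyl}-8-hydroxy-3-phenyl-7-(phenylselanyl)-2,4-dioxabicyclo[3.3.1]nonan-9-one, via pyrrolidine enamine 9 (not isolated), via keto aldehyde 10 (not isolated)
Conditions: pyrrolidine (1.1 equiv), 4 Å MS, MeCN, rt; 8 (1.0 equiv), −20 °C → rt; then AcOH–NaOAc buffer (pH ≈ 5), THF–H2O, rt → 40 °C (one flask)
Reagents that add atoms: water, O (returns the C2 carbonyl oxygen when the iminium ion is hydrolysed)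
Why: The less substituted enamine 9 (C2=C3) adds 1,4 to enal 8 to form C3–C4, buffered hydrolysis unmasks keto aldehyde 10, and its C1=C2 enol attacks the C6 aldehyde to form C1–C6, so the carbocycle, the fully substituted carbinol C1 and the carbinol C6 arise in one flask. The closest known reaction type is the Stork enamine α,α′-annulation of cyclic ketones with acrolein-type acceptors (Michael addition, then ketol closure to bicyclo[3.3.1]nonan-9-ones), and 1,3-dioxan-5-one enamines are known to undergo α,α′-annulation with other 1,3-bis-electrophiles. The one ring closure is a 6-(enolendo)-exo-trig aldol that converts the dioxane into a 2,4-dioxabicyclo[3.3.1]nonane. The three-carbon bridge can only span the two axial positions of the dioxane chair anchored by the equatorial phenyl group, so C6 replaces the axial H of C1 with retention although C1 passes through an enol (the acetal carbon stores the chirality), and only the axial C3 epimer of 10, which is reached by free epimerisation, can cyclise. C6 is set by a closed, hydrogen-bonded transition state that holds the aldehyde oxygen gauche to C2–O and so makes O6 axial and anti to O1, whereas C5 is uncontrolled and is erased in step 7. The step needs 1,4- over 1,2-addition (soft enamine, α-selanyl acceptor), reaction at C3 before C1 (A1,3 strain disfavours the tetrasubstituted enamine), ketol rather than Mannich closure (water in excess and pyrrolidine fully protonated at pH 5), and no dehydration, β-elimination or aromatisation (C1 becomes quaternary, O7 carries a silyl group, the bridgeheads of 11 cannot enolise).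

Step 6
Reactants: 11 (1R,3R,5S,8R)-1-{[(tert-butyldimethylsilyl)oxy]methyl}-8-hydroxy-3-phenyl-7-(phenylselanyl)-2,4-dioxabicyclo[3.3.1]nonan-9-one
Product: 12 (1S,3R,5S,8R,9S)-1-{[(tert-butyldimethylsilyl)oxy]methyl}-3-phenyl-7-(phenylselanyl)-2,4-dioxabicyclo[3.3.1]nonane-8,9-diol
Conditions: Me4NBH(OAc)3, MeCN–AcOH (1:1), −30 °C
Reagents that add atoms: none
Why: In this Evans–Saksena reduction the axial C6 hydroxyl binds the triacetoxyborohydride and delivers hydride to the C2 carbonyl face syn to O6, which should give the 1,3-anti diol with O2 cis to O1 and also removes the retro-aldol risk.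

Step 7
Reactants: 12 (1S,3R,5S,8R,9S)-1-{[(tert-butyldimethylsilyl)oxy]methyl}-3-phenyl-7-(phenylselanyl)-2,4-dioxabicyclo[3.3.1]nonane-8,9-diol
Product: 14 (1R,3R,5S,8S,9S)-1-{[(tert-butyldimethylsilyl)oxy]methyl}-3-phenyl-2,4-dioxabicyclo[3.3.1]non-6-ene-8,9-diol, via selenoxide 13 (not isolated)
Conditions: mCPBA (1.0 equiv), CH2Cl2, −78 °C; then i-Pr2NH, −78 °C → rt
Reagents that add atoms: none
Why: Selenoxide syn-elimination of a β-hydroxy selenide runs away from the carbinol carbon, so a C4–H is taken and the allylic alcohol C4=C5–C6(OH) should form with C6 untouched.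

Step 8
Reactants: 14 (1R,3R,5S,8S,9S)-1-{[(tert-butyldimethylsilyl)oxy]methyl}-3-phenyl-2,4-dioxabicyclo[3.3.1]non-6-ene-8,9-diol
Product: 15 (1R,3R,5S,8S,9S)-1-{[(tert-butyldimethylsilyl)oxy]methyl}-3-phenyl-2,4-dioxabicyclo[3.3.1]non-6-ene-8,9-diyl diacetate
Conditions: Ac2O, pyridine, DMAP (cat.), CH2Cl2, rt
Reagents that add atoms: acetic anhydride, CC(=O)OC(C)=O
Why: DMAP-catalysed acetylation esterifies the only two free hydroxyls (O2 and O6) while O1 and O3 are locked in the acetal and O7 is silylated, so the acetate pattern of the target is fixed without any selectivity problem.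

Step 9
Reactants: 15 (1R,3R,5S,8S,9S)-1-{[(tert-butyldimethylsilyl)oxy]methyl}-3-phenyl-2,4-dioxabicyclo[3.3.1]non-6-ene-8,9-diyl diacetate
Product: 16 (1R,2S,3S,6S)-2,6-diacetoxy-1-(hydroxymethyl)cyclohex-4-ene-1,3-diol (target numbering)
Conditions: TFA–H2O (9:1), CH2Cl2, 0 °C → rt
Reagents that add atoms: none
Why: Aqueous acid hydrolyses the benzylidene acetal through its benzylic oxocarbenium ion and cleaves the primary silyl ether in the same pot, under conditions in which acetates normally neither hydrolyse nor migrate.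

Step 10
Reactants: 16 (1R,2S,3S,6S)-2,6-diacetoxy-1-(hydroxymethyl)cyclohex-4-ene-1,3-diol
Product: 17 (1R,2S,3S,6S)-2,6-diacetoxy-1-[(benzoyloxy)methyl]cyclohex-4-ene-1,3-diol (target numbering)
Conditions: BzCl (1.05 equiv), pyridine, CH2Cl2, −40 → 0 °C
Reagents that add atoms: benzoyl chloride, O=C(Cl)c1ccccc1
Why: Kinetically controlled selective acylation at low temperature should take the primary O7 hydroxyl in preference to the secondary allylic O3 and the tertiary O1 hydroxyl.

Step 11
Reactants: 17 (1R,2S,3S,6S)-2,6-diacetoxy-1-[(benzoyloxy)methyl]cyclohex-4-ene-1,3-diol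
Product: 18 (1R,2S,3R,6S)-2,6-diacetoxy-3-(benzoyloxy)-1-[(benzoyloxy)methyl]cyclohex-4-en-1-ol (target numbering), the target
Conditions: PPh3, DIAD, BzOH, toluene, 0 °C → rt
Reagents that add atoms: benzoic acid, O=C(O)c1ccccc1
Why: The Mitsunobu reaction activates only the pseudoaxial secondary allylic C3 hydroxyl (the tertiary O1–H is inert) and benzoate displaces it by SN2 from the face opposite to the cis C2 acetate, which cannot participate, so C3 is inverted in the same step that installs its ester.

**Compound list**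
1 | 4,6-O-[(R)-benzylidene]-D-glucopyranose (anomeric mixture) | OC1O[C@@H]2CO[C@@H](c3ccccc3)O[C@H]2[C@H](O)[C@H]1O | starting material
2 | 2,4-O-[(R)-benzylidene]-D-erythrose | O[C@@H]1CO[C@@H](c2ccccc2)O[C@H]1C=O | intermediate
3 | 2,4-O-[(R)-benzylidene]-D-erythritol, (2R,4S,5R)-4-(hydroxymethyl)-2-phenyl-1,3-dioxan-5-ol | O[C@@H]1CO[C@@H](c2ccccc2)O[C@H]1CO | intermediate
4 | (2R,4S,5R)-4-{[(tert-butyldimethylsilyl)oxy]methyl}-2-phenyl-1,3-dioxan-5-ol | O[C@@H]1CO[C@@H](c2ccccc2)O[C@H]1CO[Si](C)(C)C(C)(C)C | intermediate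
5 | (2R,4S)-4-{[(tert-butyldimethylsilyl)oxy]methyl}-2-phenyl-1,3-dioxan-5-one | O=C1CO[C@@H](c2ccccc2)O[C@H]1CO[Si](C)(C)C(C)(C)C | intermediate
6 | acrolein (prop-2-enal) | C=CC=O | starting material
7 | 3-chloro-2-(phenylselanyl)propanal (racemic) | O=CC(CCl)[Se]c1ccccc1 | intermediate
8 | 2-(phenylselanyl)prop-2-enal | C=C(C=O)[Se]c1ccccc1 | intermediate
9 | pyrrolidine enamine of 5 (C2=C3 double bond, C1 and acetal carbon as in 5) | CC(C)(C)[Si](C)(C)OC[C@@H]1O[C@H](c2ccccc2)OC=C1N1CCCC1 | intermediate
10 | keto aldehyde: 5 carrying an axial CH2CH(SePh)CHO chain at C3, cis to H-1 and to the acetal H | O=CC([Se]c1ccccc1)C[C@@H]1O[C@@H](c2ccccc2)O[C@@H](CO[Si](C)(C)C(C)(C)C)C1=O | intermediate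
11 | (1R,3R,5S,8R)-1-{[(tert-butyldimethylsilyl)oxy]methyl}-8-hydroxy-3-phenyl-7-(phenylselanyl)-2,4-dioxabicyclo[3.3.1]nonan-9-one | O[C@H]1C([Se]c4ccccc4)C[C@@H]2O[C@@H](c3ccccc3)O[C@@]1(CO[Si](C)(C)C(C)(C)C)C2=O | intermediate
12 | (1S,3R,5S,8R,9S)-1-{[(tert-butyldimethylsilyl)oxy]methyl}-3-phenyl-7-(phenylselanyl)-2,4-dioxabicyclo[3.3.1]nonane-8,9-diol | O[C@H]1C([Se]c4ccccc4)C[C@@H]2O[C@@H](c3ccccc3)O[C@@]1(CO[Si](C)(C)C(C)(C)C)[C@H]2O | intermediate
13 | selenoxide of 12 | O[C@H]1C([Se](=O)c4ccccc4)C[C@@H]2O[C@@H](c3ccccc3)O[C@@]1(CO[Si](C)(C)C(C)(C)C)[C@H]2O | intermediate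
14 | (1R,3R,5S,8S,9S)-1-{[(tert-butyldimethylsilyl)oxy]methyl}-3-phenyl-2,4-dioxabicyclo[3.3.1]non-6-ene-8,9-diol | O[C@H]1C=C[C@@H]2O[C@@H](c3ccccc3)O[C@@]1(CO[Si](C)(C)C(C)(C)C)[C@H]2O | intermediate
15 | (1R,3R,5S,8S,9S)-1-{[(tert-butyldimethylsilyl)oxy]methyl}-3-phenyl-2,4-dioxabicyclo[3.3.1]non-6-ene-8,9-diyl diacetate | CC(=O)O[C@H]1C=C[C@@H]2O[C@@H](c3ccccc3)O[C@@]1(CO[Si](C)(C)C(C)(C)C)[C@H]2OC(C)=O | intermediate
16 | (1R,2S,3S,6S)-2,6-diacetoxy-1-(hydroxymethyl)cyclohex-4-ene-1,3-diol (target numbering) | CC(=O)O[C@H]1C=C[C@H](O)[C@H](OC(C)=O)[C@@]1(O)CO | intermediate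
17 | (1R,2S,3S,6S)-2,6-diacetoxy-1-[(benzoyloxy)methyl]cyclohex-4-ene-1,3-diol (target numbering) | CC(=O)O[C@H]1C=C[C@H](O)[C@H](OC(C)=O)[C@@]1(O)COC(=O)c1ccccc1 | intermediate
18 | (1R,2S,3R,6S)-2,6-diacetoxy-3-(benzoyloxy)-1-[(benzoyloxy)methyl]cyclohex-4-en-1-ol (target numbering) | CC(=O)O[C@H]1C=C[C@@H](OC(=O)c2ccccc2)[C@H](OC(C)=O)[C@@]1(O)COC(=O)c1ccccc1 | target

**Totals**
Total step count: 11.
Longest linear sequence: 10 steps from 1 (steps 1–3 and 5–11). Step 4 is a one-step branch from 6.

**Steps most likely to fail**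

Step 5.
- What may go wrong: the amine may be retained at C6 through Mannich instead of ketol closure. The enal may suffer 1,2-addition or oligomerise. The silyloxy group may be lost by β-elimination from the C1 enol. Control at C6 may erode if the aldol step becomes reversible.
- Fallback (amine-free; cycloaddition and a metal-chelated aldol instead of enamine chemistry), setting out from 5: kinetic enolisation with in situ silylation (LiHMDS, TMSCl, THF, −78 °C) gives the trimethylsilyl enol ether F1.
- An inverse-electron-demand hetero-Diels–Alder reaction of F1 with 8 as the 1-oxadiene (heat or Yb(fod)3) forms C3–C4 and gives the 2-silyloxy-3,4-dihydro-2H-pyran F2, which is isolated.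
- Mild aqueous acid releases 10. A chelating soft enolisation (MgBr2·OEt2, i-Pr2NEt, CH2Cl2) then closes C1–C6 through a magnesium-bridged transition state. The route is rejoined at 11.

Step 11.
- What may go wrong: benzoate may attack in the SN2′ sense at C5, elimination may give a diene that aromatises, or the hydrogen-bonded cis-1,3-diol may be activated only sluggishly.
- Fallback (oxidation, directed reduction and acylation instead of substitution), setting out from 17: Dess–Martin oxidation gives the 4-en-3-one F3.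
- Evans–Saksena reduction (Me4NBH(OAc)3, MeCN–AcOH, −30 °C) is now directed by the tertiary O1 hydroxyl. It delivers hydride to the face syn to O1 and gives the C3-inverted allylic alcohol F4.
- Benzoylation (BzCl, pyridine, DMAP) rejoins the route at 18.

Step 9.
- What may go wrong: acetyl groups may migrate among the three hydroxyls that are set free at once, the bridged acetal may cleave incompletely, or the allylic C3–O bond may ionise in strong aqueous acid.
- Fallback (staged, partly non-aqueous deprotection that also makes the selective acylation of step 10 unnecessary), setting out from 15: HF·pyridine in THF gives the primary alcohol F5.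
- Benzoylation (BzCl, pyridine), with O1 and O3 still locked, gives the C7 benzoate F6.
- Acetal exchange with propane-1,3-dithiol and BF3·OEt2 in CH2Cl2 at low temperature frees O1 and O3. The route is rejoined at 17.

**Further compounds**
F1 | step 5 | trimethylsilyl enol ether of 5 (C2=C3) | CC(C)(C)[Si](C)(C)OC[C@@H]1O[C@H](c2ccccc2)OC=C1O[Si](C)(C)C
F2 | step 5 | hetero-Diels–Alder adduct of F1 and 8, a cis-fused 2-(trimethylsilyloxy)-5-(phenylselanyl)-3,4-dihydro-2H-pyran (new C3–C4 and C2–O6 bonds on the axial face) | C[Si](C)(C)O[C@@]12OC=C([Se]c3ccccc3)C[C@@H]1O[C@@H](c1ccccc1)O[C@H]2CO[Si](C)(C)C(C)(C)C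
F3 | step 11 | 4-en-3-one derived from 17 | CC(=O)O[C@H]1C=CC(=O)[C@H](OC(C)=O)[C@@]1(O)COC(=O)c1ccccc1
F4 | step 11 | (1R,2S,3R,6S)-2,6-diacetoxy-1-[(benzoyloxy)methyl]cyclohex-4-ene-1,3-diol (target numbering) | CC(=O)O[C@H]1C=C[C@@H](O)[C@H](OC(C)=O)[C@@]1(O)COC(=O)c1ccccc1
F5 | step 9 | 15 with a free C7 hydroxyl | CC(=O)O[C@H]1C=C[C@@H]2O[C@@H](c3ccccc3)O[C@@]1(CO)[C@H]2OC(C)=O
F6 | step 9 | C7 benzoate of F5 | CC(=O)O[C@H]1C=C[C@@H]2O[C@@H](c3ccccc3)O[C@@]1(COC(=O)c4ccccc4)[C@H]2OC(C)=O
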